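Everything rests on disconnecting the C4–C4a bond of the flavanone. Ring A is a phloroglucinol ring in which C5, C6, C7 and C8 are substituted, so C4a, ortho to O1 and O5 and para to O7, is its only open carbon; an acyl group tethered through O1–C2–C3 can close nowhere else. One operation, an intramolecular Friedel–Crafts acylation of a mixed anhydride, makes C4–C4a and ring C while leaving the C2 stereocentre, set earlier by Mitsunobu inversion, untouched. Its substrate is the (S)-3-aryloxy-3-phenylpropanoic acid that already carries the C6 benzyl arm, the three-ring C8 arm and all six phenols as benzyl ethers.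

Key step: step 14

Remark: sarmentosumin A has six phenolic hydroxyls, so the cyclisation substrate and product are hexa-O-benzyl ethers and the last step cleaves six benzyl groups; locants C2 to C8a are those of the flavanone.

Step 1
Reactants: 1 2-(benzyloxy)benzyl bromide; 2 [4-(benzyloxy)-3-formylphenyl]boronic acid
Product: 3 2-(benzyloxy)-5-[2-(benzyloxy)benzyl]benzaldehyde
Conditions: PdCl2(dppf), K2CO3, THF/H2O (10:1), 65 °C
Reagents that add atoms: none
Why: A Suzuki–Miyaura sp3–sp2 coupling should join the benzylic bromide to the arylboronic acid, since oxidative addition into the benzylic C–Br bond is fast, the aldehyde is inert, and boron sits para to the benzyloxy group so the methylene bridge lands there while the ortho formyl group is kept for the next bridge.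

Step 2
Reactants: 3 2-(benzyloxy)-5-[2-(benzyloxy)benzyl]benzaldehyde
Product: 4 {2-(benzyloxy)-5-[2-(benzyloxy)benzyl]phenyl}methanol
Conditions: NaBH4, THF/MeOH, 0 °C
Reagents that add atoms: none
Why: Borohydride reduction of an aryl aldehyde to the benzylic alcohol is chemoselective, because benzyl ethers and the diarylmethane are inert to NaBH4.

Step 3
Reactants: 4 {2-(benzyloxy)-5-[2-(benzyloxy)benzyl]phenyl}methanol
Product: 5 1-(benzyloxy)-4-[2-(benzyloxy)benzyl]-2-(bromomethyl)benzene
Conditions: PBr3, CH2Cl2, 0 °C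
Reagents that add atoms: phosphorus tribromide BrP(Br)Br
Why: PBr3 should convert the primary benzylic alcohol into the bromide by SN2 displacement of the phosphite ester, conditions under which aryl benzyl ethers survive.

Step 4
Reactants: 5 1-(benzyloxy)-4-[2-(benzyloxy)benzyl]-2-(bromomethyl)benzene; 2 [4-(benzyloxy)-3-formylphenyl]boronic acid
Product: 6 2-(benzyloxy)-5-{2-(benzyloxy)-5-[2-(benzyloxy)benzyl]benzyl}benzaldehyde
Conditions: PdCl2(dppf), K2CO3, THF/H2O (10:1), 65 °C
Reagents that add atoms: none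
Why: A second Suzuki–Miyaura sp3–sp2 coupling with the same boronic acid repeats the bridge-forming event and should deliver the complete three-ring arm with a formyl group ortho to the terminal benzyloxy group, ready for union with ring A.

Step 5
Reactants: 7 4-bromo-2,6-difluorobenzaldehyde
Product: 8 2,6-bis(benzyloxy)-4-bromobenzaldehyde
Conditions: BnOH, NaH, THF/DMF, 0 °C to rt
Reagents that add atoms: benzyl alcohol OCc1ccccc1
Why: Twofold nucleophilic aromatic substitution (SNAr) by benzyloxide should replace both fluorides, which are activated by the ortho formyl group and leave far faster than the para bromide, so the oxygen pattern around the future C6 carbon is fixed by the starting material and not by a regioselective substitution.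

Step 6
Reactants: 8 2,6-bis(benzyloxy)-4-bromobenzaldehyde; 9 1-(benzyloxy)-2-bromobenzene
Product: 11 (RS)-[2,6-bis(benzyloxy)-4-bromophenyl][2-(benzyloxy)phenyl]methanol, via aryl Grignard reagent 10 (not isolated)
Conditions: 9, Mg, THF, reflux; then 8, THF, 0 °C to rt; aq NH4Cl
Reagents that add atoms: none
Why: Grignard 1,2-addition of the aryl nucleophile to the aldehyde should give the diaryl carbinol (racemic, the centre being erased in step 7), the aryl bromide of 8 being inert to the organomagnesium reagent at these temperatures.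

Step 7
Reactants: 11 (RS)-[2,6-bis(benzyloxy)-4-bromophenyl][2-(benzyloxy)phenyl]methanol
Product: 12 1,3-bis(benzyloxy)-2-[2-(benzyloxy)benzyl]-5-bromobenzene
Conditions: Et3SiH, TFA, CH2Cl2, 0 °C
Reagents that add atoms: none
Why: Ionic hydrogenation should work because TFA ionises the benzhydrylic alcohol to a cation stabilised by three ortho alkoxy groups and Et3SiH traps it with hydride, leaving the aryl bromide and the benzyl ethers intact.

Step 8
Reactants: 12 1,3-bis(benzyloxy)-2-[2-(benzyloxy)benzyl]-5-bromobenzene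
Product: 13 3,5-bis(benzyloxy)-4-[2-(benzyloxy)benzyl]phenol
Conditions: Pd2(dba)3, tBuXPhos, KOH, 1,4-dioxane/H2O, 100 °C; then dilute HCl
Reagents that add atoms: potassium hydroxide [K+].[OH-]
Why: Palladium-catalysed C–O cross-coupling of the aryl bromide with hydroxide, in which the bulky biaryl phosphine favours release of the phenol over diaryl ether formation, should install the future O1 para to the benzyl arm, and benzyl ethers tolerate hot aqueous KOH.

Step 9
Reactants: 13 3,5-bis(benzyloxy)-4-[2-(benzyloxy)benzyl]phenol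
Product: 14 3,5-bis(benzyloxy)-4-[2-(benzyloxy)benzyl]-2-bromophenol
Conditions: NBS (1.0 equiv), CH2Cl2, −78 °C
Reagents that add atoms: N-bromosuccinimide O=C1CCC(=O)N1Br
Why: Electrophilic aromatic bromination should give one monobromide, because the trioxygenated ring is by far the most nucleophilic arene and its two free positions, both ortho to the hydroxyl, are equivalent by symmetry.

Step 10
Reactants: 14 3,5-bis(benzyloxy)-4-[2-(benzyloxy)benzyl]-2-bromophenol; 6 2-(benzyloxy)-5-{2-(benzyloxy)-5-[2-(benzyloxy)benzyl]benzyl}benzaldehyde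
Product: 16 3,5-bis(benzyloxy)-4-[2-(benzyloxy)benzyl]-2-[(RS)-(2-(benzyloxy)-5-{2-(benzyloxy)-5-[2-(benzyloxy)benzyl]benzyl}phenyl)(hydroxy)methyl]phenol, via dilithiated phenoxide 15 (not isolated)
Conditions: n-BuLi (2.2 equiv), THF, −78 °C; then 6, −78 °C to −20 °C; H2O
Reagents that add atoms: none
Why: Deprotonation and bromine–lithium exchange should give the ortho-lithiated lithium phenoxide, which adds 1,2 to the aldehyde of 6 and joins the two fragments at the future C8 (carbinol centre racemic and erased in step 11), exchange at −78 °C being faster than lithiation of the benzylic ether positions.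

Step 11
Reactants: 16 ortho-hydroxybenzhydrol from step 10
Product: 17 3,5-bis(benzyloxy)-4-[2-(benzyloxy)benzyl]-2-(2-(benzyloxy)-5-{2-(benzyloxy)-5-[2-(benzyloxy)benzyl]benzyl}benzyl)phenol
Conditions: Et3SiH, TFA, CH2Cl2, 0 °C
Reagents that add atoms: none
Why: Ionic hydrogenation should reduce the carbinol, since acid turns the ortho-hydroxybenzhydrol into a stabilised cation (ortho-quinone methide) that Et3SiH reduces to the methylene bridge without touching the benzyl ethers or the free phenol.

Step 12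
Reactants: 17 ring A phenol bearing both arms; 18 ethyl (R)-3-hydroxy-3-phenylpropanoate
Product: 19 ethyl (3S)-3-[3,5-bis(benzyloxy)-4-[2-(benzyloxy)benzyl]-2-(2-(benzyloxy)-5-{2-(benzyloxy)-5-[2-(benzyloxy)benzyl]benzyl}benzyl)phenoxy]-3-phenylpropanoate
Conditions: PPh3, DIAD, toluene, 0 °C to rt
Reagents that add atoms: none
Why: Mitsunobu etherification should let the phenol, which keeps one unsubstituted ortho position, displace the activated secondary benzylic hydroxyl by SN2 with inversion, so the (R)-alcohol gives the (S)-aryl ether whose carbon becomes C2 of the flavanone.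

Step 13
Reactants: 19 ethyl (S)-3-aryloxy-3-phenylpropanoate from step 12
Product: 20 (3S)-3-[3,5-bis(benzyloxy)-4-[2-(benzyloxy)benzyl]-2-(2-(benzyloxy)-5-{2-(benzyloxy)-5-[2-(benzyloxy)benzyl]benzyl}benzyl)phenoxy]-3-phenylpropanoic acid
Conditions: LiOH·H2O, THF/MeOH/H2O, 0 °C to rt; then 1 M HCl
Reagents that add atoms: lithium hydroxide [Li+].[OH-]
Why: Saponification of the ethyl ester at low temperature should outrun E1cB loss of the electron-rich aryloxide, the carboxylate formed no longer eliminates, and the stereocentre is not involved.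

Step 14
Reactants: 20 (S)-3-aryloxy-3-phenylpropanoic acid, all six phenols as benzyl ethers
Product: 22 (2S)-5,7-bis(benzyloxy)-6-[2-(benzyloxy)benzyl]-8-(2-(benzyloxy)-5-{2-(benzyloxy)-5-[2-(benzyloxy)benzyl]benzyl}benzyl)-2-phenylchroman-4-one, via mixed trifluoroacetic anhydride 21 (not isolated)
Conditions: TFAA (2 equiv), CH2Cl2, 0 °C to rt
Reagents that add atoms: none
Why: TFAA converts the acid into the mixed anhydride 21, whose alkanoyl carbon (as such or as the derived acylium ion) is attacked by C4a of ring A to give an arenium ion that rearomatises by proton loss, which is an intramolecular Friedel–Crafts acylation of the kind used to close 3-aryloxypropanoic acids to chroman-4-ones. Ring C closes as a six-membered ring, 6-exo-trig at the acyl carbon, with the O1–C2–C3 tether holding the electrophile over the neighbouring ring position. No stereocentre is created, and C2, set in step 12, takes part in no bond change and should keep its S configuration. Regioselectivity needs no control because C4a is the only unsubstituted carbon of ring A and is activated by O1 and O5 (ortho) and O7 (para). Chemoselectivity over the mono-oxygenated arm rings follows from the much higher nucleophilicity of the trioxygenated ring and from the six-membered intramolecular transition state. Working without a strong Lewis acid and at low temperature should keep the benzyl ethers, the benzylic C2–O1 bond and the β-aryloxy acyl unit from ionising or eliminating.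

Step 15
Reactants: 22 hexa-O-benzyl sarmentosumin A
Product: 23 sarmentosumin A, (2S)-5,7-dihydroxy-6-(2-hydroxybenzyl)-8-(2-hydroxy-5-{2-hydroxy-5-[2-hydroxybenzyl]benzyl}benzyl)-2-phenylchroman-4-one
Conditions: H2 (1 atm), Pd/C, EtOAc/MeOH, rt
Reagents that add atoms: none
Why: Catalytic hydrogenolysis cleaves the six aryl benzyl ethers under neutral conditions, whereas the ketone, the diarylmethane bridges and the ring C–O bond at C2 react much more slowly, so stopping at complete debenzylation should give the target without ring opening or loss of configuration.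

Compound list
1 | 2-(benzyloxy)benzyl bromide | BrCc1ccccc1OCc1ccccc1 | starting material
2 | [4-(benzyloxy)-3-formylphenyl]boronic acid | O=Cc1cc(B(O)O)ccc1OCc1ccccc1 | starting material
3 | 2-(benzyloxy)-5-[2-(benzyloxy)benzyl]benzaldehyde | O=Cc1cc(Cc2ccccc2OCc2ccccc2)ccc1OCc1ccccc1 | intermediate
4 | {2-(benzyloxy)-5-[2-(benzyloxy)benzyl]phenyl}methanol | OCc1cc(Cc2ccccc2OCc2ccccc2)ccc1OCc1ccccc1 | intermediate
5 | 1-(benzyloxy)-4-[2-(benzyloxy)benzyl]-2-(bromomethyl)benzene | BrCc1cc(Cc2ccccc2OCc2ccccc2)ccc1OCc1ccccc1 | intermediate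
6 | 2-(benzyloxy)-5-{2-(benzyloxy)-5-[2-(benzyloxy)benzyl]benzyl}benzaldehyde | O=Cc1cc(Cc2cc(Cc3ccccc3OCc3ccccc3)ccc2OCc2ccccc2)ccc1OCc1ccccc1 | intermediate
7 | 4-bromo-2,6-difluorobenzaldehyde | O=Cc1c(F)cc(Br)cc1F | starting material
8 | 2,6-bis(benzyloxy)-4-bromobenzaldehyde | O=Cc1c(OCc2ccccc2)cc(Br)cc1OCc1ccccc1 | intermediate
9 | 1-(benzyloxy)-2-bromobenzene | Brc1ccccc1OCc1ccccc1 | starting material
10 | [2-(benzyloxy)phenyl]magnesium bromide | Br[Mg]c1ccccc1OCc1ccccc1 | intermediate
11 | (RS)-[2,6-bis(benzyloxy)-4-bromophenyl][2-(benzyloxy)phenyl]methanol | OC(c1ccccc1OCc1ccccc1)c1c(OCc2ccccc2)cc(Br)cc1OCc1ccccc1 | intermediate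
12 | 1,3-bis(benzyloxy)-2-[2-(benzyloxy)benzyl]-5-bromobenzene | Brc1cc(OCc2ccccc2)c(Cc2ccccc2OCc2ccccc2)c(OCc2ccccc2)c1 | intermediate
13 | 3,5-bis(benzyloxy)-4-[2-(benzyloxy)benzyl]phenol | Oc1cc(OCc2ccccc2)c(Cc2ccccc2OCc2ccccc2)c(OCc2ccccc2)c1 | intermediate
14 | 3,5-bis(benzyloxy)-4-[2-(benzyloxy)benzyl]-2-bromophenol | Oc1cc(OCc2ccccc2)c(Cc2ccccc2OCc2ccccc2)c(OCc2ccccc2)c1Br | intermediate
15 | lithium 3,5-bis(benzyloxy)-4-[2-(benzyloxy)benzyl]-2-lithiophenoxide | [Li]Oc1cc(OCc2ccccc2)c(Cc2ccccc2OCc2ccccc2)c(OCc2ccccc2)c1[Li] | intermediate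
16 | 3,5-bis(benzyloxy)-4-[2-(benzyloxy)benzyl]-2-[(RS)-(2-(benzyloxy)-5-{2-(benzyloxy)-5-[2-(benzyloxy)benzyl]benzyl}phenyl)(hydroxy)methyl]phenol | Oc1cc(OCc2ccccc2)c(Cc2ccccc2OCc2ccccc2)c(OCc2ccccc2)c1C(O)c1cc(Cc2cc(Cc3ccccc3OCc3ccccc3)ccc2OCc2ccccc2)ccc1OCc1ccccc1 | intermediate
17 | 3,5-bis(benzyloxy)-4-[2-(benzyloxy)benzyl]-2-(2-(benzyloxy)-5-{2-(benzyloxy)-5-[2-(benzyloxy)benzyl]benzyl}benzyl)phenol | Oc1cc(OCc2ccccc2)c(Cc2ccccc2OCc2ccccc2)c(OCc2ccccc2)c1Cc1cc(Cc2cc(Cc3ccccc3OCc3ccccc3)ccc2OCc2ccccc2)ccc1OCc1ccccc1 | intermediate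
18 | ethyl (R)-3-hydroxy-3-phenylpropanoate | CCOC(=O)C[C@H](c1ccccc1)O | starting material
19 | ethyl (3S)-3-[3,5-bis(benzyloxy)-4-[2-(benzyloxy)benzyl]-2-(2-(benzyloxy)-5-{2-(benzyloxy)-5-[2-(benzyloxy)benzyl]benzyl}benzyl)phenoxy]-3-phenylpropanoate | CCOC(=O)C[C@@H](c1ccccc1)Oc1cc(OCc2ccccc2)c(Cc2ccccc2OCc2ccccc2)c(OCc2ccccc2)c1Cc1cc(Cc2cc(Cc3ccccc3OCc3ccccc3)ccc2OCc2ccccc2)ccc1OCc1ccccc1 | intermediate
20 | (3S)-3-[3,5-bis(benzyloxy)-4-[2-(benzyloxy)benzyl]-2-(2-(benzyloxy)-5-{2-(benzyloxy)-5-[2-(benzyloxy)benzyl]benzyl}benzyl)phenoxy]-3-phenylpropanoic acid | OC(=O)C[C@@H](c1ccccc1)Oc1cc(OCc2ccccc2)c(Cc2ccccc2OCc2ccccc2)c(OCc2ccccc2)c1Cc1cc(Cc2cc(Cc3ccccc3OCc3ccccc3)ccc2OCc2ccccc2)ccc1OCc1ccccc1 | intermediate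
21 | mixed anhydride of acid 20 with trifluoroacetic acid, (3S) | FC(F)(F)C(=O)OC(=O)C[C@@H](c1ccccc1)Oc1cc(OCc2ccccc2)c(Cc2ccccc2OCc2ccccc2)c(OCc2ccccc2)c1Cc1cc(Cc2cc(Cc3ccccc3OCc3ccccc3)ccc2OCc2ccccc2)ccc1OCc1ccccc1 | intermediate
22 | hexa-O-benzyl sarmentosumin A, (2S)-5,7-bis(benzyloxy)-6-[2-(benzyloxy)benzyl]-8-(2-(benzyloxy)-5-{2-(benzyloxy)-5-[2-(benzyloxy)benzyl]benzyl}benzyl)-2-phenylchroman-4-one | O=C1C[C@@H](c2ccccc2)Oc2c(Cc3cc(Cc4cc(Cc5ccccc5OCc5ccccc5)ccc4OCc4ccccc4)ccc3OCc3ccccc3)c(OCc3ccccc3)c(Cc3ccccc3OCc3ccccc3)c(OCc3ccccc3)c21 | intermediate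
23 | sarmentosumin A, (2S)-5,7-dihydroxy-6-(2-hydroxybenzyl)-8-(2-hydroxy-5-{2-hydroxy-5-[2-hydroxybenzyl]benzyl}benzyl)-2-phenylchroman-4-one | O=C1C[C@@H](c2ccccc2)Oc2c(Cc3cc(Cc4cc(Cc5ccccc5O)ccc4O)ccc3O)c(O)c(Cc3ccccc3O)c(O)c21 | target

Total step count: 15. Longest linear sequence: 11 steps (steps 5 to 15, from 7); the three-ring arm is made in a 4-step branch (steps 1 to 4) that joins at step 10.

Steps most likely to fail

Step 14 (ring closure). The activated acid may lose the aryloxide by β-elimination, the acid released may ionise the benzylic C2–O1 bond and erode configuration, or intermolecular trifluoroacetylation at C4a may compete with cyclisation. The fallback reverses the polarity of the same bond formation and sets out from 20. Bromination of the only free ring A position with NBS (CH2Cl2, −78 °C) should give (3S)-3-[3,5-bis(benzyloxy)-4-[2-(benzyloxy)benzyl]-2-bromo-6-(2-(benzyloxy)-5-{2-(benzyloxy)-5-[2-(benzyloxy)benzyl]benzyl}benzyl)phenoxy]-3-phenylpropanoic acid F1. Treatment with n-BuLi (2.2 equiv, THF, −78 °C) then forms the lithium carboxylate and exchanges bromine for lithium, and the aryllithium attacks the carboxylate (Parham cyclisation). After aqueous work-up the route is rejoined at 22.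

Step 12 (Mitsunobu etherification). Dehydration of the β-hydroxy ester to ethyl cinnamate may outrun substitution by the hindered, weakly acidic phenol, and any SN1 character at the benzylic carbon would erode enantiopurity. The fallback sets out from 17 and uses an alcohol without an acidifying carbonyl group. Mitsunobu coupling (PPh3, DIAD, toluene) with (R)-3-[(tert-butyldimethylsilyl)oxy]-1-phenylpropan-1-ol F2, obtained by silylating the primary hydroxyl of commercial (R)-1-phenylpropane-1,3-diol (TBSCl, imidazole), should give with inversion the tert-butyldimethylsilyl ether of the (S)-3-aryloxy-3-phenylpropan-1-ol F3. TBAF in THF frees the (S)-3-aryloxy-3-phenylpropan-1-ol F4, and TEMPO with PhI(OAc)2 in aqueous MeCN oxidises the primary alcohol to the acid, rejoining the route at 20.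

Step 10 (fragment union). Exchange on the electron-rich phenoxide may be slow or incomplete, lithiation at a benzylic ether position may compete, or the aryllithium may be quenched before it meets the aldehyde. The fallback sets out from 13 and 6 and avoids organolithium chemistry by a boron-templated ortho-hydroxyalkylation. Phenylboronic acid with catalytic propionic acid in refluxing toluene (water removal) should condense phenol and aldehyde, ortho-specifically, into 5,7-bis(benzyloxy)-6-[2-(benzyloxy)benzyl]-4-(2-(benzyloxy)-5-{2-(benzyloxy)-5-[2-(benzyloxy)benzyl]benzyl}phenyl)-2-phenyl-4H-1,3,2-benzodioxaborinine F5. Ionic hydrogenation (Et3SiH, TFA, CH2Cl2, 0 °C) cleaves the benzylic C–O bond and, after work-up, frees the phenol, rejoining the route at 17 and bypassing 14 to 16.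

Further compounds
F1 | step 14 | (3S)-3-[3,5-bis(benzyloxy)-4-[2-(benzyloxy)benzyl]-2-bromo-6-(2-(benzyloxy)-5-{2-(benzyloxy)-5-[2-(benzyloxy)benzyl]benzyl}benzyl)phenoxy]-3-phenylpropanoic acid | OC(=O)C[C@@H](c1ccccc1)Oc1c(Br)c(OCc2ccccc2)c(Cc2ccccc2OCc2ccccc2)c(OCc2ccccc2)c1Cc1cc(Cc2cc(Cc3ccccc3OCc3ccccc3)ccc2OCc2ccccc2)ccc1OCc1ccccc1
F2 | step 12 | (R)-3-[(tert-butyldimethylsilyl)oxy]-1-phenylpropan-1-ol | CC(C)(C)[Si](C)(C)OCC[C@H](c1ccccc1)O
F3 | step 12 | tert-butyldimethylsilyl ether of (3S)-3-[3,5-bis(benzyloxy)-4-[2-(benzyloxy)benzyl]-2-(2-(benzyloxy)-5-{2-(benzyloxy)-5-[2-(benzyloxy)benzyl]benzyl}benzyl)phenoxy]-3-phenylpropan-1-ol | CC(C)(C)[Si](C)(C)OCC[C@@H](c1ccccc1)Oc1cc(OCc2ccccc2)c(Cc2ccccc2OCc2ccccc2)c(OCc2ccccc2)c1Cc1cc(Cc2cc(Cc3ccccc3OCc3ccccc3)ccc2OCc2ccccc2)ccc1OCc1ccccc1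
F4 | step 12 | (3S)-3-[3,5-bis(benzyloxy)-4-[2-(benzyloxy)benzyl]-2-(2-(benzyloxy)-5-{2-(benzyloxy)-5-[2-(benzyloxy)benzyl]benzyl}benzyl)phenoxy]-3-phenylpropan-1-ol | OCC[C@@H](c1ccccc1)Oc1cc(OCc2ccccc2)c(Cc2ccccc2OCc2ccccc2)c(OCc2ccccc2)c1Cc1cc(Cc2cc(Cc3ccccc3OCc3ccccc3)ccc2OCc2ccccc2)ccc1OCc1ccccc1
F5 | step 10 | (RS)-5,7-bis(benzyloxy)-6-[2-(benzyloxy)benzyl]-4-(2-(benzyloxy)-5-{2-(benzyloxy)-5-[2-(benzyloxy)benzyl]benzyl}phenyl)-2-phenyl-4H-1,3,2-benzodioxaborinine | B1(c2ccccc2)Oc2cc(OCc3ccccc3)c(Cc3ccccc3OCc3ccccc3)c(OCc3ccccc3)c2C(c2cc(Cc3cc(Cc4ccccc4OCc4ccccc4)ccc3OCc3ccccc3)ccc2OCc2ccccc2)O1
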